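The synthesis rests on cutting the C4–C4a bond of ring C, which unfolds the flavanone into an open-chain (S)-3-aryl-3-aryloxypropanoic acid. C4a sits ortho to O1 and to the oxygen on C5, and para to the oxygen on C7 of ring A. The two carbons flanking the ether oxygen of a 3,5-bis(benzyloxy)phenoxy group are interchangeable. Activating the acid as its mixed trifluoroacetic anhydride therefore closes ring C in one operation, as one regioisomer, with C2 untouched. The precursor already carries all three stereocentres. The erythro (7''R,8''S) chain, a bis-TBS ether, comes from an Evans aldol and a benzylic inversion. C2 is set by transfer hydrogenation and Mitsunobu etherification.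

Key step: step 13

Locants: flavanone numbering is used (O1, C2–C4, C4a, C5–C8, C8a; ring B primed). In the side chain, C7'' is benzylic, C8'' bears the aryloxy group and C9'' is CH2O. The target is (2S,7''R,8''S), erythro in the side chain.
Abbreviations: Bn = benzyl; TBS = tert-butyldimethylsilyl; EC–O– = {(1R,2S)-1-[4-(benzyloxy)-3-methoxyphenyl]-1,3-bis[(tert-butyldimethylsilyl)oxy]propan-2-yl}oxy.
Protecting groups: TBS on O7''/O9'' and benzyl on the three phenols tolerate cold, dilute CF3CO2H. Both leave under non-basic conditions, which a base-sensitive flavanone requires.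
Assumption: phloroglucinol, methyl syringate, O-benzylvanillin and (4R)-4-benzyl-3-(chloroacetyl)-1,3-oxazolidin-2-one are taken as catalogue compounds; the last would otherwise cost one N-acylation of (R)-4-benzyloxazolidin-2-one with chloroacetyl chloride.

Step 1
Reactants: 1 phloroglucinol (benzene-1,3,5-triol)
Product: 2 3,5-bis(benzyloxy)phenol
Conditions: BnBr (2 equiv), K2CO3, DMF, rt; chromatography
Reagents that add atoms: benzyl bromide, BrCc1ccccc1
Why: Williamson ether synthesis with two equivalents of halide should make the diether the main member of a statistical set, from which mono- and triether are removed by chromatography.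

Step 2
Reactants: 3 methyl syringate (methyl 4-hydroxy-3,5-dimethoxybenzoate); 4 (4R)-4-benzyl-3-(chloroacetyl)-1,3-oxazolidin-2-one
Product: 5 methyl 4-{2-[(4R)-4-benzyl-2-oxo-1,3-oxazolidin-3-yl]-2-oxoethoxy}-3,5-dimethoxybenzoate
Conditions: K2CO3, DMF, 40 °C
Reagents that add atoms: none
Why: Williamson-type SN2 displacement on the activated alpha-chloro imide by a hindered, weakly basic phenoxide that is too poor an acyl acceptor to cleave the imide.

Step 3
Reactants: 5 aryloxyacetyl imide; 6 O-benzylvanillin (4-(benzyloxy)-3-methoxybenzaldehyde)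
Product: 9 threo (syn) aldol imide methyl 4-{[(1S,2R)-1-[4-(benzyloxy)-3-methoxyphenyl]-3-[(4R)-4-benzyl-2-oxo-1,3-oxazolidin-3-yl]-1-hydroxy-3-oxopropan-2-yl]oxy}-3,5-dimethoxybenzoate, via Z-boron enolate 7 (not isolated), via boron aldolate 8 (not isolated)
Conditions: Bu2BOTf, i-Pr2NEt, CH2Cl2, −78 → 0 °C; 6, −78 → 0 °C; pH 7 buffer, MeOH, 30% H2O2, 0 °C
Reagents that add atoms: none
Why: Evans syn aldol reaction, in which soft enolisation gives the Z-boron enolate, and this adds through a Zimmerman–Traxler chair on the face away from the benzyl group of the (R)-auxiliary, setting C8'' (S once C9'' is reduced) and C7'' (S, threo), a reaction type established for aryloxyacetyl imides and aromatic aldehydes.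

Step 4
Reactants: 9 threo aldol imide
Product: 10 threo diol methyl 4-{[(1S,2S)-1-[4-(benzyloxy)-3-methoxyphenyl]-1,3-dihydroxypropan-2-yl]oxy}-3,5-dimethoxybenzoate
Conditions: NaBH4, THF–H2O (4:1), 0 °C → rt
Reagents that add atoms: none
Why: Chemoselective borohydride reduction of the activated imide carbonyl removes the auxiliary and gives the C9'' alcohol, while the aromatic methyl ester is inert to NaBH4 and neither stereocentre is touched.

Step 5
Reactants: 10 threo diol
Product: 11 methyl 4-{[(1S,2S)-1-[4-(benzyloxy)-3-methoxyphenyl]-3-[(tert-butyldimethylsilyl)oxy]-1-hydroxypropan-2-yl]oxy}-3,5-dimethoxybenzoate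
Conditions: TBSCl (1.05 equiv), imidazole, CH2Cl2, 0 °C
Reagents that add atoms: tert-butyldimethylsilyl chloride, CC(C)(C)[Si](C)(C)Cl
Why: Sterically controlled monosilylation, since the primary C9'' hydroxyl reacts far faster with TBSCl than the hindered secondary benzylic one.

Step 6
Reactants: 11 threo C7'' alcohol
Product: 12 erythro ester methyl 4-{[(1R,2S)-1-[4-(benzyloxy)-3-methoxyphenyl]-3-[(tert-butyldimethylsilyl)oxy]-1-[(4-nitrobenzoyl)oxy]propan-2-yl]oxy}-3,5-dimethoxybenzoate
Conditions: 4-O2NC6H4CO2H, PPh3, DIAD, toluene, 0 °C → rt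
Reagents that add atoms: 4-nitrobenzoic acid, O=C(O)c1ccc([N+](=O)[O-])cc1
Why: Mitsunobu inversion, in which the acidic carboxylate displaces the C7'' oxyphosphonium group in an SN2 sense and turns 7''S into 7''R (threo to erythro), the withdrawing C8'' aryloxy and C9'' silyloxy groups disfavouring ionisation; this inversion is known for beta-aryl ether lignin-type carbinols.

Step 7
Reactants: 12 erythro 4-nitrobenzoate
Product: 13 erythro alcohol methyl 4-{[(1R,2S)-1-[4-(benzyloxy)-3-methoxyphenyl]-3-[(tert-butyldimethylsilyl)oxy]-1-hydroxypropan-2-yl]oxy}-3,5-dimethoxybenzoate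
Conditions: K2CO3 (0.3 equiv), MeOH–THF, 0 °C → rt
Reagents that add atoms: none
Why: Base-catalysed transesterification removes the activated nitrobenzoate with retention at C7'' because only the acyl–oxygen bond breaks; the ring B methyl ester merely exchanges methoxide for methoxide, and any O9''-to-O7'' silyl shift would be levelled by the next step.

Step 8
Reactants: 13 erythro alcohol
Product: 14 methyl 4-(EC–O)-3,5-dimethoxybenzoate
Conditions: TBSOTf, 2,6-lutidine, CH2Cl2, 0 °C
Reagents that add atoms: tert-butyldimethylsilyl triflate, CC(C)(C)[Si](C)(C)OS(=O)(=O)C(F)(F)F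
Why: Silyl triflate/lutidine silylation overcomes the hindrance of the secondary benzylic hydroxyl under non-ionising, buffered conditions.

Step 9
Reactants: 14 bis-TBS methyl benzoate
Product: 15 methyl 3-[4-(EC–O)-3,5-dimethoxyphenyl]-3-oxopropanoate
Conditions: MeOAc, LiN(SiMe3)2 (excess), THF, −78 → 0 °C; AcOH
Reagents that add atoms: methyl acetate, COC(C)=O
Why: Crossed Claisen condensation of a non-enolisable aryl ester with the lithium enolate of methyl acetate, driven by deprotonation of the beta-keto ester and helped by an ester carbonyl that feels only two meta methoxy groups and a twisted para alkoxy group.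

Step 10
Reactants: 15 beta-keto ester
Product: 16 methyl (3R)-3-[4-(EC–O)-3,5-dimethoxyphenyl]-3-hydroxypropanoate
Conditions: RuCl[(R,R)-TsDPEN](p-cymene) (1 mol %), HCO2H–Et3N (5:2), EtOAc, 30 °C
Reagents that add atoms: none
Why: Noyori asymmetric transfer hydrogenation of an aryl beta-keto ester, in which the (R,R)-catalyst delivers hydride to the ketone face fixed by the CH–pi contact between p-cymene and ring B, so the R carbinol should arise under catalyst control remote from the side-chain stereocentres.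

Step 11
Reactants: 16 (R)-beta-hydroxy ester; 2 3,5-bis(benzyloxy)phenol
Product: 17 methyl (3S)-3-[3,5-bis(benzyloxy)phenoxy]-3-[4-(EC–O)-3,5-dimethoxyphenyl]propanoate
Conditions: PPh3, DIAD (slow addition), toluene, 0 °C → rt
Reagents that add atoms: none
Why: Mitsunobu etherification, in which the phenoxide displaces the oxyphosphonium group by SN2 with inversion (R to S, the future C2), ring B stabilising a cation only weakly and the cold non-polar medium limiting elimination.

Step 12
Reactants: 17 aryl ether methyl ester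
Product: 18 (3S)-3-[3,5-bis(benzyloxy)phenoxy]-3-[4-(EC–O)-3,5-dimethoxyphenyl]propanoic acid
Conditions: LiOH, THF–MeOH–H2O, 0 °C → rt; 0.5 M HCl to pH 4, 0 °C
Reagents that add atoms: lithium hydroxide, [Li+].[OH-]
Why: Saponification of the unhindered methyl ester by acyl–oxygen cleavage is faster than alpha-deprotonation, so E1cB loss of the aryloxide should not compete, and the carboxylate formed is immune to it; silyl and benzyl ethers are stable.

Step 13
Reactants: 18 (S)-3-aryl-3-aryloxypropanoic acid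
Product: 20 (2S)-5,7-bis(benzyloxy)-2-[4-(EC–O)-3,5-dimethoxyphenyl]chroman-4-one, via acyl trifluoroacetate 19 (not isolated)
Conditions: (CF3CO)2O (1.1 equiv), CH2Cl2 (0.01 M), −20 → 0 °C; cold aq NaHCO3
Reagents that add atoms: none
Why: The acid attacks (CF3CO)2O to give acyl trifluoroacetate 19, whose acyl carbon (as such or as the derived acylium ion) is attacked by the ring A carbon next to the ether oxygen, and loss of a proton from the arenium ion restores aromaticity and releases CF3CO2H. This is an intramolecular Friedel–Crafts acylation of a 3-aryloxypropanoic acid, the standard entry to chroman-4-ones and flavanones. Ring C closes in a six-membered mode that is 6-exo-trig at the acyl carbon (6-exo-dig for a free acylium ion), with the C4a–C8a bond of the arene inside the new ring. No stereocentre is created, and C2 should stay S because no base is present to trigger E1cB loss of the aryloxide and because cold, high-dilution conditions keep the liberated acid too dilute to ionise the benzylic C2–O1 or C7''–O bonds, ring B offering a cation at C2 only two meta methoxy groups and a twisted para alkoxy group. Regioselectivity needs no control, since only the two carbons flanking O1 can reach the acyl carbon and both give the same flavanone after rotation about the O1–C8a bond. Chemoselectivity rests on the phloroglucinol-type ring being by far the best nucleophile, on a near-stoichiometric charge of anhydride that limits trifluoroacetylation of ring A, and on deactivation of ring A by the new ketone.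

Step 14
Reactants: 20 protected flavanone
Product: 21 (2S)-5,7-bis(benzyloxy)-2-(4-{[(1R,2S)-1-[4-(benzyloxy)-3-methoxyphenyl]-1,3-dihydroxypropan-2-yl]oxy}-3,5-dimethoxyphenyl)chroman-4-one
Conditions: HF·pyridine, pyridine, THF, 0 °C → rt
Reagents that add atoms: none
Why: Fluoride-mediated desilylation in a buffered, mildly acidic medium, chosen over basic Bu4NF because base would open ring C by retro-oxa-Michael reaction and scramble C2; the still benzylated guaiacyl phenol cannot form a quinone methide at C7''.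

Step 15
Reactants: 21 tri-O-benzyl flavanone diol
Product: 22 target, (2S)-5,7-dihydroxy-2-(4-{[(1R,2S)-1,3-dihydroxy-1-(4-hydroxy-3-methoxyphenyl)propan-2-yl]oxy}-3,5-dimethoxyphenyl)chroman-4-one
Conditions: H2 (1 atm), 10% Pd/C, EtOAc–MeOH, rt, stopped after uptake of three equivalents
Reagents that add atoms: none
Why: Catalytic hydrogenolysis of three aryl benzyl ethers in neutral solvent should be faster than cleavage of the secondary benzylic C7''–OH and C2–O1 bonds or reduction of the vinylogous-ester-like C4 ketone, so all three stereocentres survive.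

Compound list
1 | phloroglucinol | Oc1cc(O)cc(O)c1 | starting material
2 | 3,5-bis(benzyloxy)phenol | Oc1cc(OCc2ccccc2)cc(OCc2ccccc2)c1 | intermediate
3 | methyl syringate | COC(=O)c1cc(OC)c(O)c(OC)c1 | starting material
4 | (4R)-4-benzyl-3-(chloroacetyl)-1,3-oxazolidin-2-one | O=C(CCl)N1C(=O)OC[C@H]1Cc1ccccc1 | starting material
5 | methyl 4-{2-[(4R)-4-benzyl-2-oxo-1,3-oxazolidin-3-yl]-2-oxoethoxy}-3,5-dimethoxybenzoate | COC(=O)c1cc(OC)c(OCC(=O)N2C(=O)OC[C@H]2Cc2ccccc2)c(OC)c1 | intermediate
6 | O-benzylvanillin | COc1cc(C=O)ccc1OCc1ccccc1 | starting material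
7 | Z-dibutylboron enolate of 5 (not isolated) | CCCCB(CCCC)O/C(=C\Oc1c(OC)cc(C(=O)OC)cc1OC)N1C(=O)OC[C@H]1Cc1ccccc1 | intermediate
8 | dibutylboron aldolate of 9 (not isolated) | COc1cc([C@H](OB(CCCC)CCCC)[C@H](C(=O)N2C(=O)OC[C@H]2Cc2ccccc2)Oc2c(OC)cc(C(=O)OC)cc2OC)ccc1OCc1ccccc1 | intermediate
9 | threo (syn) aldol imide, (1S,2R) in the propan-2-yl unit, (4R)-auxiliary | COc1cc([C@H](O)[C@H](C(=O)N2C(=O)OC[C@H]2Cc2ccccc2)Oc2c(OC)cc(C(=O)OC)cc2OC)ccc1OCc1ccccc1 | intermediate
10 | threo (1S,2S)-diol | COc1cc([C@H](O)[C@H](CO)Oc2c(OC)cc(C(=O)OC)cc2OC)ccc1OCc1ccccc1 | intermediate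
11 | threo (1S,2S)-alcohol, O9''-TBS | COc1cc([C@H](O)[C@H](CO[Si](C)(C)C(C)(C)C)Oc2c(OC)cc(C(=O)OC)cc2OC)ccc1OCc1ccccc1 | intermediate
12 | erythro (1R,2S)-4-nitrobenzoate, O9''-TBS | COc1cc([C@@H](OC(=O)c2ccc([N+](=O)[O-])cc2)[C@H](CO[Si](C)(C)C(C)(C)C)Oc2c(OC)cc(C(=O)OC)cc2OC)ccc1OCc1ccccc1 | intermediate
13 | erythro (1R,2S)-alcohol, O9''-TBS | COc1cc([C@@H](O)[C@H](CO[Si](C)(C)C(C)(C)C)Oc2c(OC)cc(C(=O)OC)cc2OC)ccc1OCc1ccccc1 | intermediate
14 | methyl 4-(EC–O)-3,5-dimethoxybenzoate | COc1cc([C@@H](O[Si](C)(C)C(C)(C)C)[C@H](CO[Si](C)(C)C(C)(C)C)Oc2c(OC)cc(C(=O)OC)cc2OC)ccc1OCc1ccccc1 | intermediate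
15 | methyl 3-[4-(EC–O)-3,5-dimethoxyphenyl]-3-oxopropanoate | COc1cc([C@@H](O[Si](C)(C)C(C)(C)C)[C@H](CO[Si](C)(C)C(C)(C)C)Oc2c(OC)cc(C(=O)CC(=O)OC)cc2OC)ccc1OCc1ccccc1 | intermediate
16 | methyl (3R)-3-[4-(EC–O)-3,5-dimethoxyphenyl]-3-hydroxypropanoate | COc1cc([C@@H](O[Si](C)(C)C(C)(C)C)[C@H](CO[Si](C)(C)C(C)(C)C)Oc2c(OC)cc([C@H](O)CC(=O)OC)cc2OC)ccc1OCc1ccccc1 | intermediate
17 | methyl (3S)-3-[3,5-bis(benzyloxy)phenoxy]-3-[4-(EC–O)-3,5-dimethoxyphenyl]propanoate | COc1cc([C@@H](O[Si](C)(C)C(C)(C)C)[C@H](CO[Si](C)(C)C(C)(C)C)Oc2c(OC)cc([C@H](CC(=O)OC)Oc3cc(OCc4ccccc4)cc(OCc4ccccc4)c3)cc2OC)ccc1OCc1ccccc1 | intermediate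
18 | (3S)-3-[3,5-bis(benzyloxy)phenoxy]-3-[4-(EC–O)-3,5-dimethoxyphenyl]propanoic acid | COc1cc([C@@H](O[Si](C)(C)C(C)(C)C)[C@H](CO[Si](C)(C)C(C)(C)C)Oc2c(OC)cc([C@H](CC(=O)O)Oc3cc(OCc4ccccc4)cc(OCc4ccccc4)c3)cc2OC)ccc1OCc1ccccc1 | intermediate
19 | acyl trifluoroacetate of 18 (not isolated) | COc1cc([C@@H](O[Si](C)(C)C(C)(C)C)[C@H](CO[Si](C)(C)C(C)(C)C)Oc2c(OC)cc([C@H](CC(=O)OC(=O)C(F)(F)F)Oc3cc(OCc4ccccc4)cc(OCc4ccccc4)c3)cc2OC)ccc1OCc1ccccc1 | intermediate
20 | (2S)-5,7-bis(benzyloxy)-2-[4-(EC–O)-3,5-dimethoxyphenyl]chroman-4-one | COc1cc([C@@H](O[Si](C)(C)C(C)(C)C)[C@H](CO[Si](C)(C)C(C)(C)C)Oc2c(OC)cc([C@@H]3CC(=O)c4c(OCc5ccccc5)cc(OCc5ccccc5)cc4O3)cc2OC)ccc1OCc1ccccc1 | intermediate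
21 | (2S,7''R,8''S)-tri-O-benzyl flavanone diol | COc1cc([C@@H](O)[C@H](CO)Oc2c(OC)cc([C@@H]3CC(=O)c4c(OCc5ccccc5)cc(OCc5ccccc5)cc4O3)cc2OC)ccc1OCc1ccccc1 | intermediate
22 | (2S)-5,7-dihydroxy-2-(4-{[(1R,2S)-1,3-dihydroxy-1-(4-hydroxy-3-methoxyphenyl)propan-2-yl]oxy}-3,5-dimethoxyphenyl)chroman-4-one | COc1cc([C@@H](O)[C@H](CO)Oc2c(OC)cc([C@@H]3CC(=O)c4c(O)cc(O)cc4O3)cc2OC)ccc1O | target

Total step count: 15. Longest linear sequence: 14 steps (steps 2–15, from methyl syringate 3).

Steps most likely to fail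

1. Step 13 (ring closure).
- What may go wrong: acid-induced ionisation at the benzylic C2–O1 or C7''–O bonds with erosion of configuration, loss of silyl groups, trifluoroacetylation of ring A, or intermolecular acylation.
- Fallback: the same C4–C4a bond is made with reversed polarity and without acid, by a Parham-type anionic cyclisation. Setting out from 2, iodination with N-iodosuccinimide (CH2Cl2, −20 °C) should give 3,5-bis(benzyloxy)-2-iodophenol F1 after separation from its 4-iodo isomer. Mitsunobu etherification of 16 with this phenol (PPh3, DIAD, toluene, 0 °C) should give methyl (3S)-3-[3,5-bis(benzyloxy)-2-iodophenoxy]-3-[4-(EC–O)-3,5-dimethoxyphenyl]propanoate F2. Iodine–lithium exchange (n-BuLi, THF, −95 °C) outruns deprotonation and external ester addition, so the aryllithium should attack the internal ester. A cold AcOH quench comes back to the route at 20.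

2. Step 11 (aryl ether formation).
- What may go wrong: elimination across the acidic alpha-hydrogens of the beta-hydroxy ester instead of substitution, or partial ionisation with incomplete inversion.
- Fallback: the ester is taken out of play during the substitution. Setting out from 16, LiBH4 (THF, 0 °C → rt) should give (1R)-1-[4-(EC–O)-3,5-dimethoxyphenyl]propane-1,3-diol F3. Pivaloyl chloride in pyridine at 0 °C should acylate only the primary hydroxyl to give the (3R)-3-hydroxy-3-arylpropyl pivalate F4. Mitsunobu etherification with 2 then runs on a carbinol without acidic neighbours, as in the 3-aryloxy-3-arylpropylamine drug series, and should give the (3S)-3-[3,5-bis(benzyloxy)phenoxy]-3-arylpropyl pivalate F5. i-Bu2AlH (CH2Cl2, −78 °C) should free the (3S)-3-[3,5-bis(benzyloxy)phenoxy]-3-arylpropan-1-ol F6. TEMPO/PhI(OAc)2 in MeCN–H2O should oxidise it to the acid, which comes back to the route at 18.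

3. Step 6 (inversion at C7'').
- What may go wrong: sluggish activation of the hindered carbinol, or partial SN1 character at the electron-rich benzylic centre with poor threo-to-erythro conversion.
- Fallback: oxidation and reduction replace the substitution. Setting out from 11, Dess–Martin periodinane (NaHCO3, CH2Cl2, 0 °C) should give methyl 4-{[(2S)-1-[4-(benzyloxy)-3-methoxyphenyl]-3-[(tert-butyldimethylsilyl)oxy]-1-oxopropan-2-yl]oxy}-3,5-dimethoxybenzoate F7 without base that could epimerise C8''. Zn(BH4)2 (Et2O, −30 °C) should then reduce it under Cram chelate control. Zinc bridges the ketone oxygen and the C8'' aryloxy oxygen, aided by the flanking methoxy groups, and hydride enters from the side of the C8'' hydrogen. This should give the anti (erythro) alcohol and come back to the route at 13.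

Further compounds
F1 | step 13 | 3,5-bis(benzyloxy)-2-iodophenol | Oc1cc(OCc2ccccc2)cc(OCc2ccccc2)c1I
F2 | step 13 | methyl (3S)-3-[3,5-bis(benzyloxy)-2-iodophenoxy]-3-[4-(EC–O)-3,5-dimethoxyphenyl]propanoate | COc1cc([C@@H](O[Si](C)(C)C(C)(C)C)[C@H](CO[Si](C)(C)C(C)(C)C)Oc2c(OC)cc([C@H](CC(=O)OC)Oc3cc(OCc4ccccc4)cc(OCc4ccccc4)c3I)cc2OC)ccc1OCc1ccccc1
F3 | step 11 | (1R)-1-[4-(EC–O)-3,5-dimethoxyphenyl]propane-1,3-diol | COc1cc([C@@H](O[Si](C)(C)C(C)(C)C)[C@H](CO[Si](C)(C)C(C)(C)C)Oc2c(OC)cc([C@H](O)CCO)cc2OC)ccc1OCc1ccccc1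
F4 | step 11 | (3R)-3-hydroxy-3-[4-(EC–O)-3,5-dimethoxyphenyl]propyl pivalate | COc1cc([C@@H](O[Si](C)(C)C(C)(C)C)[C@H](CO[Si](C)(C)C(C)(C)C)Oc2c(OC)cc([C@H](O)CCOC(=O)C(C)(C)C)cc2OC)ccc1OCc1ccccc1
F5 | step 11 | (3S)-3-[3,5-bis(benzyloxy)phenoxy]-3-[4-(EC–O)-3,5-dimethoxyphenyl]propyl pivalate | COc1cc([C@@H](O[Si](C)(C)C(C)(C)C)[C@H](CO[Si](C)(C)C(C)(C)C)Oc2c(OC)cc([C@H](CCOC(=O)C(C)(C)C)Oc3cc(OCc4ccccc4)cc(OCc4ccccc4)c3)cc2OC)ccc1OCc1ccccc1
F6 | step 11 | (3S)-3-[3,5-bis(benzyloxy)phenoxy]-3-[4-(EC–O)-3,5-dimethoxyphenyl]propan-1-ol | COc1cc([C@@H](O[Si](C)(C)C(C)(C)C)[C@H](CO[Si](C)(C)C(C)(C)C)Oc2c(OC)cc([C@H](CCO)Oc3cc(OCc4ccccc4)cc(OCc4ccccc4)c3)cc2OC)ccc1OCc1ccccc1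
F7 | step 6 | methyl 4-{[(2S)-1-[4-(benzyloxy)-3-methoxyphenyl]-3-[(tert-butyldimethylsilyl)oxy]-1-oxopropan-2-yl]oxy}-3,5-dimethoxybenzoate | COc1cc(C(=O)[C@H](CO[Si](C)(C)C(C)(C)C)Oc2c(OC)cc(C(=O)OC)cc2OC)ccc1OCc1ccccc1
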